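Teferin is cut at the C6 ester and at the C4–isopropyl bond. This leaves a hydroazulenone in which C4 of five-membered ring A (C1–C5) is a ketone lying between C3 and ring-fusion C5. That arrangement marks ring A as a Nazarov product, so the route rests on the C1–C2 bond. It is made by 4π closure of a cross-conjugated dienone. One arm is the tetrasubstituted C5=C1 double bond of seven-membered ring B, with the methyl in place on C1. The other is a C2=C3 arm carrying silicon on C2. One operation closes ring A, creates quaternary C1 under control of the C6 silyloxy centre, and fixes the alkene at C2=C3. The precursor is a 7-silyloxy-2,5-dimethylcyclohepta-1,4-dienyl (E)-2-(trimethylsilyl)vinyl ketone.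

Key step: step 8

Numbering: daucane numbering is used throughout, also for the atoms of open-chain and monocyclic precursors (C1 quaternary carbon, C2 and C3 ring A methylenes, C4 carbinol carbon, C5 ring-fusion CH, C6 ester-bearing carbon, C7, C8(CH3)=C9, C10).

Remark on the chemistry: C6 is carried with the configuration of the target, because two-point binding of the Lewis acid is expected to place the C1 methyl trans to the C6 oxygen; the ring fusion is expected to be cis after the key step and is turned trans by equilibration at C5 in step 11.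

Step 1
Reactants: 1 ethyl glyoxylate; 2 isobutene
Product: 3 ethyl (S)-2-hydroxy-4-methylpent-4-enoate
Conditions: (S)-BINOL (10 mol %), TiCl2(Oi-Pr)2 (10 mol %), 4 Å MS, CH2Cl2, −30 °C
Reagents that add atoms: none
Why: Catalytic asymmetric glyoxylate-ene reaction in which the (S)-BINOL–titanium Lewis acid binds the aldehyde and exposes one face to isobutene in a six-membered ene transition state, setting C6 as S, the configuration it keeps to the end.

Step 2
Reactants: 3 ethyl (S)-2-hydroxy-4-methylpent-4-enoate
Product: 4 ethyl (S)-2-(tert-butyldimethylsilyloxy)-4-methylpent-4-enoate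
Conditions: TBSCl, imidazole, DMF, rt
Reagents that add atoms: tert-butyldimethylsilyl chloride, CC(C)(C)[Si](C)(C)Cl
Why: Imidazole-promoted silylation of a secondary alcohol touches no stereocentre, and the bulky ether later screens C6–H from base.

Step 3
Reactants: 4 ethyl (S)-2-(tert-butyldimethylsilyloxy)-4-methylpent-4-enoate
Product: 5 (S)-2-(tert-butyldimethylsilyloxy)-N-methoxy-N,4-dimethylpent-4-enamide
Conditions: MeNH(OMe)·HCl, i-PrMgCl, THF, −20 °C
Reagents that add atoms: N,O-dimethylhydroxylamine hydrochloride, CNOC.Cl
Why: Weinreb amide formation by aminolysis of the ester with the chloromagnesium amide is fast at low temperature, so the α-silyloxy centre C6 should not epimerise.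

Step 4
Reactants: 5 (S)-2-(tert-butyldimethylsilyloxy)-N-methoxy-N,4-dimethylpent-4-enamide; 6 4-bromopent-1-ene
Product: 8 (6S)-6-(tert-butyldimethylsilyloxy)-4,8-dimethylnona-1,8-dien-5-one (both epimers at the methyl-bearing carbon), via pent-4-en-2-ylmagnesium bromide 7 (not isolated)
Conditions: 6, Mg, THF, 0–20 °C, used at once; then 5, THF, 0 °C; aq NH4Cl
Reagents that add atoms: none
Why: Grignard addition to a Weinreb amide stops at the chelated tetrahedral adduct and gives the ketone on quench; the secondary homoallyl reagent is made and used cold to forestall its cyclopropylcarbinyl rearrangement, and the C1 epimer mixture is harmless because C1 becomes sp2 in step 6.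

Step 5
Reactants: 8 (6S)-6-(tert-butyldimethylsilyloxy)-4,8-dimethylnona-1,8-dien-5-one
Product: 9 (2S)-2-(tert-butyldimethylsilyloxy)-4,7-dimethylcyclohept-4-en-1-one (both C7 epimers)
Conditions: second-generation Grubbs catalyst RuCl2(=CHPh)(PCy3)(H2IMes) (5 mol %), CH2Cl2 (0.005 M), reflux
Reagents that add atoms: none
Why: Ring-closing metathesis between the monosubstituted and the 1,1-disubstituted alkene forms the trisubstituted C8=C9 alkene of ring B with loss of ethene, a closure well within reach of this catalyst for seven-membered rings.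

Step 6
Reactants: 9 (2S)-2-(tert-butyldimethylsilyloxy)-4,7-dimethylcyclohept-4-en-1-one
Product: 11 (7S)-7-(tert-butyldimethylsilyloxy)-2,5-dimethylcyclohepta-1,4-dien-1-yl trifluoromethanesulfonate, via potassium enolate 10 (not isolated)
Conditions: KN(SiMe3)2, THF, −78 °C; then Comins' reagent, −78 to 0 °C
Reagents that add atoms: N-(5-chloropyridin-2-yl)bis(trifluoromethanesulfonimide), Clc1ccc(nc1)N(S(=O)(=O)C(F)(F)F)S(=O)(=O)C(F)(F)F
Why: Kinetic deprotonation and O-sulfonylation (enol triflate synthesis): of the two α-methines, C6–H is screened by the silyl ether and its removal would force the C–O bond into the carbonyl plane, so the base should take C1–H and leave C6 intact.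

Step 7
Reactants: 11 (7S)-7-(tert-butyldimethylsilyloxy)-2,5-dimethylcyclohepta-1,4-dien-1-yl trifluoromethanesulfonate; 12 (E)-trimethyl[2-(tributylstannyl)ethenyl]silane
Product: 13 (E)-1-[(7S)-7-(tert-butyldimethylsilyloxy)-2,5-dimethylcyclohepta-1,4-dien-1-yl]-3-(trimethylsilyl)prop-2-en-1-one
Conditions: Pd(PPh3)4 (5 mol %), LiCl, CO (1–3 atm), THF, 55 °C
Reagents that add atoms: carbon monoxide, [C-]#[O+]
Why: Carbonylative Stille coupling, in which oxidative addition of the vinyl triflate to zerovalent palladium, CO insertion and vinyl transfer from tin with retention of the E geometry give the cross-conjugated dienone, as known for 2-methylcycloalkenyl triflates.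

Step 8
Reactants: 13 (E)-1-[(7S)-7-(tert-butyldimethylsilyloxy)-2,5-dimethylcyclohepta-1,4-dien-1-yl]-3-(trimethylsilyl)prop-2-en-1-one
Product: 15 (3aR,4S,8aS)-4-(tert-butyldimethylsilyloxy)-6,8a-dimethyl-4,5,8,8a-tetrahydroazulen-3(3aH)-one (cis-fused hydroazulenone), via aluminium dienolate 14 (not isolated)
Conditions: MeAlCl2 (2.5 equiv), CH2Cl2, −78 to −20 °C; cold aq NaHCO3
Reagents that add atoms: none
Why: Excess MeAlCl2, a Lewis acid known to chelate even silyl ethers, binds the C4 carbonyl oxygen and the C6 silyloxy oxygen at one aluminium centre, which holds the dienone in the U shape and turns it into a hydroxypentadienyl cation that closes ring A by a thermally allowed conrotatory 4π electrocyclisation (formally 5-endo-trig) between C1 and C2. The resulting oxyallyl cation has its C3 terminus β to silicon, so chloride removes Me3Si, the alkene is placed at C2=C3 only, and aluminium dienolate 14 is protonated at C5 on quench. The closest known reaction is the silicon-directed Nazarov cyclisation of cycloalkenyl β-silylvinyl ketones, including 2-methylcycloalkenyl cases that give angular methyl groups. C1 is set by torquoselectivity: with the C6–O bond locked in the dienone plane, C7 and C6–H point to opposite faces, and the rotation that swings C10 to the C7 face (nascent chair cycloheptene) and the inside methyl to the face of the small C6–H is preferred over the one that drives the methyl against C7, so the methyl ends trans to the C6 oxygen as in the target. C5 is set by protonation on the face flanked by CH3 and C6–H rather than by C7 and C10, and the flat cyclopentenone also favours this cis fusion, which is corrected in step 11. The in-plane C6–O bond is orthogonal to the π system, which disfavours ionisation and β-elimination, and the proton-scavenging aluminium reagent spares the C8=C9 alkene and the doubly allylic C10.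

Step 9
Reactants: 15 cis-fused hydroazulenone
Product: 16 (3aR,4S,8aR)-4-(tert-butyldimethylsilyloxy)-6,8a-dimethyl-1,2,4,5,8,8a-hexahydroazulen-3(3aH)-one (cis-fused)
Conditions: H2 (1 atm), RhCl(PPh3)3 (10 mol %), benzene, rt
Reagents that add atoms: none
Why: Homogeneous hydrogenation with RhCl(PPh3)3 reduces a cis-disubstituted enone alkene next to a quaternary carbon but not a trisubstituted alkene, the selectivity known from steroidal 1,4-dien-3-ones, so C8=C9 and all stereocentres are untouched.

Step 10
Reactants: 16 cis-fused silyloxy ketone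
Product: 17 (3aR,4S,8aR)-4-hydroxy-6,8a-dimethyl-1,2,4,5,8,8a-hexahydroazulen-3(3aH)-one (cis-fused)
Conditions: HF·pyridine, THF, 0 °C to rt
Reagents that add atoms: none
Why: Acidic fluoride cleaves the silyl ether without generating base, which avoids β-elimination of the C6 oxygen from the β-oxy ketone.

Step 11
Reactants: 17 cis-fused hydroxy ketone
Product: 18 (3aS,4S,8aR)-4-hydroxy-6,8a-dimethyl-1,2,4,5,8,8a-hexahydroazulen-3(3aH)-one (trans-fused)
Conditions: KOAc, EtOH, 40 °C; recovered 17 is resubmitted
Reagents that add atoms: none
Why: Base-catalysed epimerisation at C5 through the C4 enolate under thermodynamic control: in 18 C2, C4 and the C6 hydroxyl are all equatorial on the chair cycloheptene whereas 17 must place C4 axial, and with acetate as base and hydroxide as the only possible leaving group proton exchange should outrun β-elimination, as in the epimerisation of β-hydroxycyclopentanones of the prostaglandin E type.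

Step 12
Reactants: 18 trans-fused hydroxy ketone
Product: 19 jaeschkeanadiol, (3R,3aS,4S,8aR)-6,8a-dimethyl-3-(propan-2-yl)-1,2,3,3a,4,5,8,8a-octahydroazulene-3,4-diol
Conditions: i-PrMgCl, CeCl3 (dried), THF, −78 to 0 °C (excess reagent); aq NH4Cl
Reagents that add atoms: isopropylmagnesium chloride, CC(C)[Mg]Cl
Why: Organocerium 1,2-addition, which suppresses enolisation and β-hydride reduction: after deprotonation of the C6 hydroxyl the reagent attacks the C4 carbonyl of the trans-fused ketone from the face of C5–H, opposite the axial C1 methyl and the C5–C6 bond, setting C4 as R with its hydroxyl cis to the methyl.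

Step 13
Reactants: 20 vanillic acid
Product: 21 4-acetoxy-3-methoxybenzoic acid
Conditions: Ac2O, pyridine, rt; aqueous work-up
Reagents that add atoms: acetic anhydride, CC(=O)OC(C)=O
Why: Acetylation masks the phenol for the coupling, and any mixed anhydride formed at the acid is hydrolysed on aqueous work-up.

Step 14
Reactants: 19 jaeschkeanadiol; 21 4-acetoxy-3-methoxybenzoic acid
Product: 22 O-acetylteferin (C6 4-acetoxy-3-methoxybenzoate of 19)
Conditions: DCC, DMAP, CH2Cl2, rt
Reagents that add atoms: none
Why: Steglich esterification acylates the secondary C6 hydroxyl with retention, while the tertiary C4 hydroxyl is too hindered to react.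

Step 15
Reactants: 22 O-acetylteferin
Product: 23 teferin
Conditions: pyrrolidine, CH2Cl2, 0 °C
Reagents that add atoms: none
Why: Aminolysis of the aryl acetate, a far better acyl donor than the hindered alkyl benzoate, frees the phenol and leaves the C6 ester, the tertiary alcohol and the alkene untouched.

Compound list
1 | ethyl glyoxylate | CCOC(=O)C=O | starting material
2 | isobutene | CC(C)=C | starting material
3 | ethyl (S)-2-hydroxy-4-methylpent-4-enoate | CCOC(=O)[C@@H](O)CC(C)=C | intermediate
4 | ethyl (S)-2-(tert-butyldimethylsilyloxy)-4-methylpent-4-enoate | CCOC(=O)[C@@H](O[Si](C)(C)C(C)(C)C)CC(C)=C | intermediate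
5 | (S)-2-(tert-butyldimethylsilyloxy)-N-methoxy-N,4-dimethylpent-4-enamide | CON(C)C(=O)[C@@H](O[Si](C)(C)C(C)(C)C)CC(C)=C | intermediate
6 | 4-bromopent-1-ene | CC(Br)CC=C | starting material
7 | pent-4-en-2-ylmagnesium bromide (not isolated) | C=CCC(C)[Mg]Br | intermediate
8 | (6S)-6-(tert-butyldimethylsilyloxy)-4,8-dimethylnona-1,8-dien-5-one, both C4 epimers | C=CCC(C)C(=O)[C@@H](O[Si](C)(C)C(C)(C)C)CC(C)=C | intermediate
9 | (2S)-2-(tert-butyldimethylsilyloxy)-4,7-dimethylcyclohept-4-en-1-one, both C7 epimers | CC1CC=C(C)C[C@H](O[Si](C)(C)C(C)(C)C)C1=O | intermediate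
10 | potassium (7S)-7-(tert-butyldimethylsilyloxy)-2,5-dimethylcyclohepta-1,4-dien-1-olate (not isolated) | CC1=C([O-])[C@@H](O[Si](C)(C)C(C)(C)C)CC(C)=CC1.[K+] | intermediate
11 | (7S)-7-(tert-butyldimethylsilyloxy)-2,5-dimethylcyclohepta-1,4-dien-1-yl trifluoromethanesulfonate | CC1=C(OS(=O)(=O)C(F)(F)F)[C@@H](O[Si](C)(C)C(C)(C)C)CC(C)=CC1 | intermediate
12 | (E)-trimethyl[2-(tributylstannyl)ethenyl]silane | CCCC[Sn](CCCC)(CCCC)/C=C/[Si](C)(C)C | starting material
13 | (E)-1-[(7S)-7-(tert-butyldimethylsilyloxy)-2,5-dimethylcyclohepta-1,4-dien-1-yl]-3-(trimethylsilyl)prop-2-en-1-one (key-step precursor) | C[Si](C)(C)/C=C/C(=O)C1=C(C)CC=C(C)C[C@@H]1O[Si](C)(C)C(C)(C)C | intermediate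
14 | chloro(methyl)aluminium dienolate, C2=C3 and C4=C5, C1 quaternary (not isolated) | C[Al](Cl)OC1=C2[C@@H](O[Si](C)(C)C(C)(C)C)CC(C)=CC[C@@]2(C)C=C1 | intermediate
15 | cis-fused hydroazulenone, C2=C3 enone, C4 ketone, C6 OTBS trans to C1 methyl, C5-H cis to C1 methyl; daucane (1S,5R,6S) (key-step product) | CC(C)(C)[Si](C)(C)O[C@H]1CC(C)=CC[C@@]2(C)C=CC(=O)[C@@H]12 | intermediate
16 | cis-fused saturated C4 ketone, C6 OTBS; daucane (1R,5R,6S) | CC(C)(C)[Si](C)(C)O[C@H]1CC(C)=CC[C@@]2(C)CCC(=O)[C@@H]12 | intermediate
17 | cis-fused C6 hydroxy C4 ketone; daucane (1R,5R,6S) | O[C@H]1CC(C)=CC[C@@]2(C)CCC(=O)[C@@H]12 | intermediate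
18 | trans-fused C6 hydroxy C4 ketone; daucane (1R,5S,6S) | O[C@H]1CC(C)=CC[C@@]2(C)CCC(=O)[C@H]12 | intermediate
19 | jaeschkeanadiol; daucane (1R,4R,5S,6S) | O[C@H]1CC(C)=CC[C@@]2(C)CC[C@@](O)(C(C)C)[C@H]12 | intermediate
20 | vanillic acid | COc1cc(C(=O)O)ccc1O | starting material
21 | 4-acetoxy-3-methoxybenzoic acid | COc1cc(C(=O)O)ccc1OC(C)=O | intermediate
22 | O-acetylteferin | COc1cc(C(=O)O[C@H]2CC(C)=CC[C@@]3(C)CC[C@@](O)(C(C)C)[C@H]23)ccc1OC(C)=O | intermediate
23 | teferin | COc1cc(C(=O)O[C@H]2CC(C)=CC[C@@]3(C)CC[C@@](O)(C(C)C)[C@H]23)ccc1O | target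

Total step count: 15. Longest linear sequence: 14 steps (steps 1–12, 14 and 15).

Steps most likely to fail

**Step 8.** Two-point binding of the silyl ether may be too weak. The singly bound complex, with the C6–O bond perpendicular to the π system, would then compete. This would erode facial control at C1 and open the way to loss of the silyloxy group.
- Fallback: the control element is changed from a dative to a covalent one.
- Compound 13 is desilylated with HF·pyridine to the hydroxy dienone F1.
- Me2AlCl converts the free C6 hydroxyl, with loss of methane, into the chloro(methyl)aluminium alkoxide F2, which is tied to the C4 carbonyl.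
- Added MeAlCl2 triggers the same closure to the cis-fused hydroxy enone F3.
- Hydrogenation over RhCl(PPh3)3 rejoins the route at 17.

**Step 11.** β-Elimination of the C6 hydroxyl may overtake proton exchange, or the equilibrium may not lean far enough to the trans fusion.
- Fallback: the elimination is made deliberate and the oxygen is put back through boron.
- Compound 16 is treated with DBU to give the alkylidene cyclopentanone F4.
- Copper-catalysed conjugate borylation (CuCl, NaOt-Bu, a Josiphos-type chiral bisphosphine chosen for the C6 face, B2pin2, MeOH) gives the β-boryl ketone F5.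
- In F5, C5 can equilibrate under the alkoxide present without any leaving group at C6.
- Oxidation with NaBO3·4H2O, with retention at C6, comes back to the route at 18.

**Step 6.** Deprotonation may take place at C6–H instead of C1–H, which would give the wrong enol triflate and scramble C6.
- Fallback: the enolate is generated regiospecifically by reduction.
- Compound 5 is treated with but-3-enylmagnesium bromide to give the ketone F6.
- Ring-closing metathesis with the same ruthenium catalyst gives the cycloheptenone F7, whose only α-methylene is C1.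
- α-Methylenation with paraformaldehyde and i-Pr2NH·CF3CO2H gives the α-methylene ketone F8.
- Conjugate reduction with LiBH(s-Bu)3 delivers the lithium enolate F9.
- Trapping F9 with Comins' reagent rejoins the route at 11.

Further compounds
F1 | step 8 | (E)-1-[(7S)-7-hydroxy-2,5-dimethylcyclohepta-1,4-dien-1-yl]-3-(trimethylsilyl)prop-2-en-1-one | C[Si](C)(C)/C=C/C(=O)C1=C(C)CC=C(C)C[C@@H]1O
F2 | step 8 | chloro(methyl)aluminium alkoxide of F1 | C[Si](C)(C)/C=C/C(=O)C1=C(C)CC=C(C)C[C@@H]1O[Al](C)Cl
F3 | step 8 | cis-fused C6 hydroxy hydroazulenone with C2=C3 enone | O[C@H]1CC(C)=CC[C@@]2(C)C=CC(=O)[C@@H]12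
F4 | step 11 | C5=C6 alkylidene cyclopentanone | CC1=CC[C@@]2(C)CCC(=O)C2=CC1
F5 | step 11 | trans-fused C6 pinacolboryl C4 ketone | CC1(C)OB(OC1(C)C)[C@H]2CC(C)=CC[C@@]3(C)CCC(=O)[C@H]23
F6 | step 6 | (6S)-6-(tert-butyldimethylsilyloxy)-8-methylnona-1,8-dien-5-one | C=CCCC(=O)[C@@H](O[Si](C)(C)C(C)(C)C)CC(C)=C
F7 | step 6 | (2S)-2-(tert-butyldimethylsilyloxy)-4-methylcyclohept-4-en-1-one | CC1=CCCC(=O)[C@@H](O[Si](C)(C)C(C)(C)C)C1
F8 | step 6 | (2S)-2-(tert-butyldimethylsilyloxy)-4-methyl-7-methylidenecyclohept-4-en-1-one | CC1=CCC(=C)C(=O)[C@@H](O[Si](C)(C)C(C)(C)C)C1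
F9 | step 6 | lithium (7S)-7-(tert-butyldimethylsilyloxy)-2,5-dimethylcyclohepta-1,4-dien-1-olate | CC1=C([O-])[C@@H](O[Si](C)(C)C(C)(C)C)CC(C)=CC1.[Li+]
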